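**Plan**

Retrosynthesis: the three MOM ethers come off first. The two aryl–prenyl bonds (C8–CH2 and C3'–CH2) are then cut together, then the C3–C1' bond between ring C and ring B, and last ring C at O1–C2 and C3=C4.
Forward: rings A and B are bought as aromatic rings. Ring C is closed on ring A as a flat, achiral 2H-chromene, ring B is made into a boronic acid, and the two are joined at C3–C1'. Both prenyl groups follow in one operation and the phenols are freed last.
Enabling feature 1: C3 (beta carbon of a styrene fed by O1 and O7) and C1' (ortho and para to O2' and O4') are both donor carbons. They are therefore joined by insertion of the C3=C4 alkene into an aryl–rhodium bond, not by polar chemistry. Ring A holds the metal at benzylic C4, where it has no syn beta hydrogen and no beta oxygen.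
Enabling feature 2: rings A and B are the same kind of unit, a resorcinol-type ring with its prenyl group on the carbon flanked by two oxygens (C8 between O1 and O7, C3' between O2' and O4'). One twofold directed ortho-metalation therefore serves both.
Stereochemistry: the only stereocentre, C3 (R), comes from the chiral bisphosphine on rhodium in the bond-forming step, and no later step touches it.

Key step: step 5

Assumption: (R)-SEGPHOS is written as the ligand antipode that sends the aryl group to the face of C3 leading to the 3R series. The sense of induction is to be verified on the coupled product by correlation with the natural product. If it is opposite, the (S)-ligand takes its place with no other change.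

**Route**

Step 1
Reactants: 1 2,4-dihydroxybenzaldehyde
Product: 2 2-hydroxy-4-(methoxymethoxy)benzaldehyde
Conditions: MOMCl (1.1 equiv), K2CO3 (1.5 equiv), acetone, 0 °C to rt
Reagents that add atoms: chloromethyl methyl ether (MOMCl), COCCl
Why: Williamson-type acetal ether formation (MOM protection) should be selective because the 2-OH is locked in a hydrogen bond to the formyl oxygen, so only the free and more acidic 4-OH is alkylated; no stereocentre arises.

Step 2
Reactants: 2 2-hydroxy-4-(methoxymethoxy)benzaldehyde
Product: 4 7-(methoxymethoxy)-2H-chromene, via phosphonium ylide 3 (not isolated)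
Conditions: CH2=CHPPh3Br (1.2 equiv), K2CO3 (1.5 equiv), 1,4-dioxane (trace H2O), reflux
Reagents that add atoms: vinyltriphenylphosphonium bromide, C=C[P+](c1ccccc1)(c1ccccc1)c1ccccc1.[Br-]
Why: Schweizer reaction, in which the phenoxide of 2 adds to the vinylphosphonium salt (oxa-Michael addition) and the ylide 3 so formed closes the six-membered ring C by intramolecular Wittig olefination of the ortho formyl group, which fixes the double bond at C3=C4 and leaves the product flat and achiral.

Step 3
Reactants: 5 4-bromoresorcinol
Product: 6 1-bromo-2,4-bis(methoxymethoxy)benzene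
Conditions: MOMCl (2.5 equiv), K2CO3 (4 equiv), acetone, 0 °C to rt
Reagents that add atoms: chloromethyl methyl ether (MOMCl), COCCl
Why: Twofold MOM protection of both phenols, chosen because MOM ethers survive organolithium reagents and hot aqueous medium and later serve as directing groups.

Step 4
Reactants: 6 1-bromo-2,4-bis(methoxymethoxy)benzene
Product: 9 [2,4-bis(methoxymethoxy)phenyl]boronic acid, via aryllithium 7 (not isolated), via lithium aryltriisopropoxyborate 8 (not isolated)
Conditions: n-BuLi (1.05 equiv), THF, −78 °C; B(Oi-Pr)3 (1.5 equiv), −78 °C to rt; sat. aq NH4Cl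
Reagents that add atoms: triisopropyl borate, CC(C)OB(OC(C)C)OC(C)C; water, O; n-butyllithium (lithium of 7 and 8 only), [Li]CCCC
Why: Bromine–lithium exchange is far faster at −78 °C than any deprotonation, so 7 forms only at the former C–Br carbon, and its trapping with the borate ester followed by near-neutral hydrolysis of 8 is the standard boronic acid synthesis and spares the MOM groups.

Step 5
Reactants: 4 7-(methoxymethoxy)-2H-chromene; 9 [2,4-bis(methoxymethoxy)phenyl]boronic acid
Product: 10 (3R)-3-[2,4-bis(methoxymethoxy)phenyl]-7-(methoxymethoxy)chromane
Conditions: [Rh(OH)(cod)]2 (2.5 mol %) and (R)-SEGPHOS (6 mol %) premixed at 50 °C; 9 (2.5 equiv), 1,4-dioxane/H2O (10:1), 80 °C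
Reagents that add atoms: none
Why: Transmetalation of 9 to the hydroxo complex of monovalent rhodium gives an aryl–rhodium species that binds the C3=C4 double bond of 4 and inserts it in syn fashion, so that C1' becomes bonded to C3 and the metal ends on benzylic C4; a 1,4-shift of rhodium from C4 to the free ortho position C6' of the new aryl group (or direct protonolysis) and protonation by water then release 10 and return the Rh–OH catalyst. The closest known reaction type is the rhodium-catalysed asymmetric hydroarylation of 2H-chromenes and related unactivated cyclic alkenes with arylboronic acids, the alkene counterpart of the Hayashi–Miyaura addition. No ring is closed, since ring C is already in place and only its C3=C4 bond is saturated. The new stereocentre C3 is set in the insertion, in which the twofold-symmetric bisphosphine leaves only one enantiotopic face of the flat chromene open to the aryl group, and it cannot be lost afterwards because C3–H of 10 is not acidic. The step needs regioselectivity (aryl to C3, metal to C4), which ring A secures by stabilising the C4–Rh bond as a benzyl complex, whereas the reverse orientation would put rhodium beta to O1; the syn adduct has no syn beta hydrogen, so no Heck-type alkene can form. Both C3 and C1' are donor carbons that no polar reaction would join, the insertion at the metal lifts this mismatch, and an excess of the cheap 9 offsets protodeboronation.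

Step 6
Reactants: 10 (3R)-3-[2,4-bis(methoxymethoxy)phenyl]-7-(methoxymethoxy)chromane
Product: 12 (3R)-3-[2,4-bis(methoxymethoxy)-3-(3-methylbut-2-en-1-yl)phenyl]-7-(methoxymethoxy)-8-(3-methylbut-2-en-1-yl)chromane, via 8,3'-dilithio compound 11 (not isolated)
Conditions: n-BuLi (3 equiv), THF, 0 °C to rt; CuBr·SMe2 (20 mol %), prenyl bromide (4 equiv), −40 °C to rt
Reagents that add atoms: prenyl bromide (1-bromo-3-methylbut-2-ene), CC(C)=CCBr; n-butyllithium (lithium of 11 only), [Li]CCCC
Why: Twofold directed ortho-metalation followed by copper-assisted allylic substitution: C3' lies between two MOM ethers and C8 between O1 and the 7-OMOM group, so these two hydrogens are kinetically by far the most acidic (cooperative 1,3-directing effect), the benzylic C3–H and C4–H are left alone so the stereocentre should be kept, and attack at the unhindered primary end of prenyl bromide gives the linear prenyl groups.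

Step 7
Reactants: 12 (3R)-3-[2,4-bis(methoxymethoxy)-3-(3-methylbut-2-en-1-yl)phenyl]-7-(methoxymethoxy)-8-(3-methylbut-2-en-1-yl)chromane
Product: 13 kanzonol X, (3R)-3-[2,4-dihydroxy-3-(3-methylbut-2-en-1-yl)phenyl]-8-(3-methylbut-2-en-1-yl)chroman-7-ol
Conditions: cat. HCl, MeOH, 40 °C
Reagents that add atoms: none
Why: Acid-catalysed transacetalisation of the three aryl MOM ethers to methanol is a standard end game for prenylated phenols, should be faster under dilute acid at mild temperature than protonation of the trisubstituted alkenes, and does not involve C3.

**Compound list**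

1 | 2,4-dihydroxybenzaldehyde | O=Cc1ccc(O)cc1O | starting material
2 | 2-hydroxy-4-(methoxymethoxy)benzaldehyde | COCOc1ccc(C=O)c(O)c1 | intermediate
3 | {2-[2-formyl-5-(methoxymethoxy)phenoxy]ethylidene}triphenylphosphorane | COCOc1ccc(C=O)c(OCC=P(c2ccccc2)(c2ccccc2)c2ccccc2)c1 | intermediate
4 | 7-(methoxymethoxy)-2H-chromene | COCOc1ccc2c(c1)OCC=C2 | intermediate
5 | 4-bromoresorcinol | Oc1ccc(Br)c(O)c1 | starting material
6 | 1-bromo-2,4-bis(methoxymethoxy)benzene | COCOc1ccc(Br)c(OCOC)c1 | intermediate
7 | [2,4-bis(methoxymethoxy)phenyl]lithium | [Li]c1ccc(OCOC)cc1OCOC | intermediate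
8 | lithium [2,4-bis(methoxymethoxy)phenyl]triisopropoxyborate | [Li+].CC(C)O[B-](OC(C)C)(OC(C)C)c1ccc(OCOC)cc1OCOC | intermediate
9 | [2,4-bis(methoxymethoxy)phenyl]boronic acid | COCOc1ccc(B(O)O)c(OCOC)c1 | intermediate
10 | (3R)-3-[2,4-bis(methoxymethoxy)phenyl]-7-(methoxymethoxy)chromane | COCOc1ccc([C@@H]2COc3cc(OCOC)ccc3C2)c(OCOC)c1 | intermediate
11 | (3R)-8-lithio-3-[3-lithio-2,4-bis(methoxymethoxy)phenyl]-7-(methoxymethoxy)chromane | [Li]c1c(OCOC)ccc([C@@H]2COc3c(ccc(OCOC)c3[Li])C2)c1OCOC | intermediate
12 | (3R)-3-[2,4-bis(methoxymethoxy)-3-(3-methylbut-2-en-1-yl)phenyl]-7-(methoxymethoxy)-8-(3-methylbut-2-en-1-yl)chromane | CC(C)=CCc1c(OCOC)ccc([C@@H]2COc3c(ccc(OCOC)c3CC=C(C)C)C2)c1OCOC | intermediate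
13 | kanzonol X | CC(C)=CCc1c(O)ccc([C@@H]2COc3c(ccc(O)c3CC=C(C)C)C2)c1O | target

**Step count**

Total steps: 7. Longest linear sequence: 5 (steps 1, 2, 5, 6, 7; the sequence 3, 4, 5, 6, 7 is of equal length).

**Steps most likely to fail**

**Step 5.**
- What may go wrong: protodeboronation of the electron-rich, ortho-alkoxy boronic acid may outrun the slow insertion of an unactivated alkene. Facial selectivity may also be poor with an ortho-substituted aryl group.
- Fallback (sets out from 4 and 6, comes back at 10): the stereocentre and the bond are made in two separate known events.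
  - Copper-catalysed enantioselective protoboration of 4 (CuCl, NaOt-Bu, chiral bisphosphine, B2pin2, MeOH, THF, rt) puts boron on C3 and monovalent copper on benzylic C4. It should give (3R)-7-(methoxymethoxy)-3-(4,4,5,5-tetramethyl-1,3,2-dioxaborolan-2-yl)chromane F1.
  - KHF2 in MeOH/H2O converts this to potassium [(3R)-7-(methoxymethoxy)chroman-3-yl]trifluoroborate F2.
  - A stereospecific Suzuki–Miyaura coupling of this secondary alkylboron compound with bromide 6 then leads to 10. It uses the zerovalent palladium complex Pd(P(t-Bu)3)2, K2CO3, toluene/H2O, 100 °C.
  - The coupling runs with inversion at carbon, so the boron-bearing centre is made in the configuration that becomes 3R after inversion.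

**Step 6.**
- What may go wrong: the second metalation may be incomplete, and capture at the two hindered aryllithium centres may be sluggish or allyl-transposed. Either would give mixtures of partly alkylated material.
- Fallback (sets out from 10 by way of 11, comes back at 12): the polarity of the prenylation is reversed.
  - The dilithio compound 11 is quenched with I2 to give (3R)-8-iodo-3-[3-iodo-2,4-bis(methoxymethoxy)phenyl]-7-(methoxymethoxy)chromane F3. This compound can be freed from under-metalated material.
  - A twofold Stille coupling with tributyl(3-methylbut-2-en-1-yl)stannane (Pd(PPh3)4, DMF, 90 °C) then gives 12.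

**Step 7.**
- What may go wrong: acid may induce ring closure of a freed phenol onto the neighbouring prenyl double bond.
- Fallback (sets out from 12, comes back at 13): the acetals are cleaved without a Brønsted acid.
  - TMSOTf and 2,2'-bipyridyl in MeCN (0 °C to rt) turn each aryl MOM ether into the aryl silyl ether. This gives (3R)-3-[2,4-bis(trimethylsilyloxy)-3-(3-methylbut-2-en-1-yl)phenyl]-8-(3-methylbut-2-en-1-yl)-7-(trimethylsilyloxy)chromane F4.
  - Added water hydrolyses F4 to 13 at near-neutral pH.

**Further compounds**

F1 | step 5 | (3R)-7-(methoxymethoxy)-3-(4,4,5,5-tetramethyl-1,3,2-dioxaborolan-2-yl)chromane | CC1(C)OB(OC1(C)C)[C@H]1COc2cc(OCOC)ccc2C1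
F2 | step 5 | potassium [(3R)-7-(methoxymethoxy)chroman-3-yl]trifluoroborate | [K+].F[B-](F)(F)[C@H]1COc2cc(OCOC)ccc2C1
F3 | step 6 | (3R)-8-iodo-3-[3-iodo-2,4-bis(methoxymethoxy)phenyl]-7-(methoxymethoxy)chromane | COCOc1ccc([C@@H]2COc3c(ccc(OCOC)c3I)C2)c(OCOC)c1I
F4 | step 7 | (3R)-3-[2,4-bis(trimethylsilyloxy)-3-(3-methylbut-2-en-1-yl)phenyl]-8-(3-methylbut-2-en-1-yl)-7-(trimethylsilyloxy)chromane | CC(C)=CCc1c(O[Si](C)(C)C)ccc([C@@H]2COc3c(ccc(O[Si](C)(C)C)c3CC=C(C)C)C2)c1O[Si](C)(C)C
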